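Ring A is made by ring contraction of a δ-lactone, which forms the C5–C10 bond. In the target (labdane numbering) tertiary C5 and quaternary C10 are adjacent, and C5 sits next to the C4 gem-dimethyl group. C6, C5, C4, C3 and C2 are therefore laid out as a 4,4-dimethyl oxan-2-one whose carbinol carbon C2 carries a Z-enyne arm (C1, C10, methyl, silyl alkyne). One enolate Claisen shift of its silyl ketene acetal forms C5–C10, closes ring A and sets both stereocentres from the single C2 centre. The C10 ethynyl group then closes ring B by enyne metathesis, and the side chain is attached convergently.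

Key step: step 7

Remark (assumption): atom labels follow labdane-type numbering: ring A = C1–C5 and C10, ring B = C5–C10, C11–C12 link, C13 (hydroxymethyl)–C14–C15 diene, butenolide C16–C19 with the methyl on C17. Partial lactonisation of 6 is assumed to be harmless, because ester and lactone are reduced to the same diol in step 4.

Step 1
Reactants: 1 3,3-dimethylglutaric anhydride
Product: 2 5-methoxy-3,3-dimethyl-5-oxopentanoic acid
Conditions: MeOH, reflux
Reagents that add atoms: methanol, CO
Why: Alcoholysis of a cyclic anhydride, whose two carbonyl groups are equivalent, should give a single half ester.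

Step 2
Reactants: 2 5-methoxy-3,3-dimethyl-5-oxopentanoic acid; 3 propyne
Product: 5 methyl 3,3-dimethyl-5-oxooct-6-ynoate, via acid chloride 4 (not isolated)
Conditions: (COCl)2, DMF (cat.), CH2Cl2, 0 °C → rt, concentrate; then 3, PdCl2(PPh3)2 (2 mol%), CuI (4 mol%), Et3N, THF, rt
Reagents that add atoms: none
Why: Acid chloride formation followed by copper-cocatalysed acyl Sonogashira coupling should give the alkynyl ketone directly, the methyl ester being inert.

Step 3
Reactants: 5 methyl 3,3-dimethyl-5-oxooct-6-ynoate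
Product: 6 methyl (5R)-5-hydroxy-3,3-dimethyloct-6-ynoate
Conditions: Ru[(R,R)-TsNCH(Ph)CH(Ph)NH](p-cymene) (2 mol%), i-PrOH, rt
Reagents that add atoms: none
Why: Asymmetric transfer hydrogenation of an alkynyl ketone, in which the (R,R)-diamine ruthenium hydride distinguishes the alkynyl from the alkyl flank and delivers hydride to one face, should set the (R)-carbinol (the later C2).

Step 4
Reactants: 6 methyl (5R)-5-hydroxy-3,3-dimethyloct-6-ynoate
Product: 7 (5R,6Z)-7-iodo-3,3-dimethyloct-6-ene-1,5-diol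
Conditions: NaAlH2(OCH2CH2OCH3)2 (Red-Al, 4 equiv), THF, 0 °C → rt; EtOAc, 0 °C; then I2, THF, −78 → 0 °C
Reagents that add atoms: iodine, I-I
Why: The hydride reduces the ester to the primary alkoxide and the propargylic alkoxyaluminate then delivers hydride to the proximal alkyne carbon (hydroxyl-directed trans-hydroalumination), so that iodinolysis of the C–Al bond with retention should place iodine cis to the carbinol carbon (6Z) without touching the stereocentre.

Step 5
Reactants: 7 (5R,6Z)-7-iodo-3,3-dimethyloct-6-ene-1,5-diol; 8 ethynyltrimethylsilane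
Product: 9 (5R,6Z)-3,3,7-trimethyl-9-(trimethylsilyl)non-6-en-8-yne-1,5-diol
Conditions: PdCl2(PPh3)2 (3 mol%), CuI (6 mol%), i-Pr2NH, THF, rt
Reagents that add atoms: none
Why: Sonogashira coupling of an alkenyl iodide proceeds with retention of alkene geometry and tolerates free hydroxyl groups, so the alkynyl group should stay cis to the carbinol carbon.

Step 6
Reactants: 9 (5R,6Z)-3,3,7-trimethyl-9-(trimethylsilyl)non-6-en-8-yne-1,5-diol
Product: 11 (6R)-4,4-dimethyl-6-[(1Z)-2-methyl-4-(trimethylsilyl)but-1-en-3-yn-1-yl]oxan-2-one, via lactol 10 (not isolated)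
Conditions: TEMPO (0.2 equiv), PhI(OAc)2 (2.5 equiv), CH2Cl2, rt
Reagents that add atoms: none
Why: Nitroxyl-mediated oxidative lactonisation should oxidise the unhindered primary alcohol much faster than the secondary allylic one, and the hydroxy aldehyde closes to lactol 10, which is oxidised on to the δ-lactone while the carbinol centre stays untouched.

Step 7
Reactants: 11 (6R)-4,4-dimethyl-6-[(1Z)-2-methyl-4-(trimethylsilyl)but-1-en-3-yn-1-yl]oxan-2-one
Product: 14 (1S,2S)-2,6,6-trimethyl-2-[(trimethylsilyl)ethynyl]cyclohex-3-ene-1-carboxylic acid, via silyl ketene acetal 12 (not isolated), via trimethylsilyl ester 13 (not isolated)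
Conditions: LiN(i-Pr)2 (1.3 equiv), Me3SiCl/Et3N (3 equiv), THF, −78 °C → rt; toluene, 110 °C; then 1 M HCl, THF, rt
Reagents that add atoms: none
Why: Deprotonation at C5 with in situ silylation gives the cyclic silyl ketene acetal 12, whose geometry is fixed by the ring, and on heating a concerted suprafacial [3,3] sigmatropic shift should form C5–C10 while C2–O breaks and the C1=C2 alkene appears, after which silyl ester 13 is hydrolysed. The closest known reaction type is the Ireland–Claisen ring contraction of 6-alkenyl δ-lactone silyl ketene acetals to cyclohex-3-enecarboxylic acids. Ring A (C5–C4–C3–C2–C1–C10) is closed by the sigmatropic bond itself, formally a 6-endo attack of the exocyclic enolate carbon C5 on C10 of the C1=C10 alkene across the C3–C4 tether, which is possible only through a boat, bicyclo[2.2.2]octane-like array with C2 and C5 as bridgeheads. C5 is controlled by C2, because the alkenyl arm can reach only the ketene acetal face on which it stands, so the (R)-carbinol should give (S)-C5; C10 is controlled by the same suprafacial transfer together with the Z geometry, which places the alkynyl group over the C3–C4 bridge and hence trans to the C6 carboxyl, as a trans ring fusion requires. The selectivities needed are complete chirality transfer and a single C5/C10 relative configuration; the tether secures both by excluding the chair and the opposite face, and the slim alkynyl group is the substituent that fits beside the axial C4 methyl group in the boat.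

Step 8
Reactants: 14 (1S,2S)-2,6,6-trimethyl-2-[(trimethylsilyl)ethynyl]cyclohex-3-ene-1-carboxylic acid
Product: 15 [(1S,2S)-2,6,6-trimethyl-2-[(trimethylsilyl)ethynyl]cyclohex-3-en-1-yl]methanol
Conditions: LiAlH4, THF, 0 → 50 °C
Reagents that add atoms: none
Why: Hydride reduction of the hindered carboxylic acid through its aluminium carboxylate should give the primary alcohol (C6) and leave the silyl alkyne, the ring alkene and both stereocentres untouched.

Step 9
Reactants: 15 [(1S,2S)-2,6,6-trimethyl-2-[(trimethylsilyl)ethynyl]cyclohex-3-en-1-yl]methanol; 16 2-methylallylmagnesium chloride (CH2=C(CH3)CH2MgCl, 0.5 M in THF)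
Product: 18 trimethyl{[(1S,6S)-1,5,5-trimethyl-6-(3-methylbut-3-en-1-yl)cyclohex-2-en-1-yl]ethynyl}silane, via triflate 17 (not isolated)
Conditions: Tf2O, pyridine, CH2Cl2, −78 → −20 °C, cold filtration through silica; then 16, CuBr·SMe2 (10 mol%), Et2O, −78 → 0 °C
Reagents that add atoms: none
Why: A primary triflate is reactive enough for SN2 displacement even at this β-branched carbon, and copper-catalysed coupling with the allylic Grignard reagent (both allyl termini are equivalent) should form C6–C7 while the silyl group keeps the alkyne from being deprotonated.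

Step 10
Reactants: 18 trimethyl{[(1S,6S)-1,5,5-trimethyl-6-(3-methylbut-3-en-1-yl)cyclohex-2-en-1-yl]ethynyl}silane
Product: 19 (3S,4S)-3-ethynyl-3,5,5-trimethyl-4-(3-methylbut-3-en-1-yl)cyclohex-1-ene
Conditions: K2CO3, MeOH, rt
Reagents that add atoms: none
Why: Base-catalysed methanolysis of the alkynyl C–Si bond should free the terminal alkyne needed for metathesis.

Step 11
Reactants: 19 (3S,4S)-3-ethynyl-3,5,5-trimethyl-4-(3-methylbut-3-en-1-yl)cyclohex-1-ene
Product: 20 (4aS,8aS)-1-ethenyl-2,5,5,8a-tetramethyl-3,4,4a,5,6,8a-hexahydronaphthalene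
Conditions: second-generation Grubbs catalyst RuCl2(=CHPh)(H2IMes)(PCy3) (10 mol%), ethylene (1 atm), toluene, 80 °C
Reagents that add atoms: none
Why: Ring-closing enyne metathesis in the exo mode, in which the ruthenium vinylcarbene formed on C9 closes onto the 1,1-disubstituted alkene, should give the tetrasubstituted C8=C9 bond of ring B and the C11=C12 vinyl group, the quaternary C10 favouring closure and no stereocentre being involved.

Step 12
Reactants: 21 but-2-yne-1,4-diol
Product: 22 4-{[tert-butyl(dimethyl)silyl]oxy}but-2-yn-1-ol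
Conditions: NaH (1 equiv), THF, 0 °C; TBSCl (1 equiv), rt
Reagents that add atoms: tert-butyldimethylsilyl chloride, CC(C)(C)[Si](C)(C)Cl
Why: Mono-silylation of a symmetrical diol through its sparingly soluble monosodium alkoxide should stop after one hydroxyl group.

Step 13
Reactants: 22 4-{[tert-butyl(dimethyl)silyl]oxy}but-2-yn-1-ol
Product: 23 (2Z)-4-{[tert-butyl(dimethyl)silyl]oxy}-3-iodobut-2-en-1-ol
Conditions: NaAlH2(OCH2CH2OCH3)2 (Red-Al), THF, 0 °C; EtOAc; then I2, −78 °C
Reagents that add atoms: iodine, I-I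
Why: Hydroxyl-directed trans-hydroalumination followed by iodinolysis at low temperature, before the β-silyloxy alkenylalane can eliminate, should put iodine on the distal carbon cis to the CH2OH group (2Z).

Step 14
Reactants: 20 (4aS,8aS)-1-ethenyl-2,5,5,8a-tetramethyl-3,4,4a,5,6,8a-hexahydronaphthalene; 23 (2Z)-4-{[tert-butyl(dimethyl)silyl]oxy}-3-iodobut-2-en-1-ol
Product: 25 (2E)-3-({[tert-butyl(dimethyl)silyl]oxy}methyl)-5-[(4aS,8aS)-2,5,5,8a-tetramethyl-3,4,4a,5,6,8a-hexahydronaphthalen-1-yl]pent-2-en-1-ol, via B-alkyl borane 24 (not isolated)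
Conditions: 9-BBN (0.5 M in THF), 0 °C → rt; then 23, PdCl2(dppf) (5 mol%), AsPh3 (10 mol%), Cs2CO3, DMF/THF/H2O, rt
Reagents that add atoms: none
Why: 9-BBN adds selectively to the monosubstituted vinyl group with boron on C12, and the B-alkyl Suzuki–Miyaura coupling with the alkenyl iodide should form C12–C13 with retention, so that C12 ends up cis to C15 (the 13E geometry of the target).

Step 15
Reactants: 25 (2E)-3-({[tert-butyl(dimethyl)silyl]oxy}methyl)-5-[(4aS,8aS)-2,5,5,8a-tetramethyl-3,4,4a,5,6,8a-hexahydronaphthalen-1-yl]pent-2-en-1-ol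
Product: 26 (2E)-3-({[tert-butyl(dimethyl)silyl]oxy}methyl)-5-[(4aS,8aS)-2,5,5,8a-tetramethyl-3,4,4a,5,6,7,8,8a-octahydronaphthalen-1-yl]pent-2-en-1-ol
Conditions: H2 (1 atm), RhCl(PPh3)3 (5 mol%), benzene, rt
Reagents that add atoms: none
Why: Homogeneous hydrogenation with RhCl(PPh3)3 discriminates by alkene substitution, so the cis-disubstituted C1=C2 bond of ring A should be reduced while the tetrasubstituted C8=C9 and trisubstituted C13=C14 bonds remain, and no stereocentre is created.

Step 16
Reactants: 26 (2E)-3-({[tert-butyl(dimethyl)silyl]oxy}methyl)-5-[(4aS,8aS)-2,5,5,8a-tetramethyl-3,4,4a,5,6,7,8,8a-octahydronaphthalen-1-yl]pent-2-en-1-ol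
Product: 27 (2E)-3-({[tert-butyl(dimethyl)silyl]oxy}methyl)-5-[(4aS,8aS)-2,5,5,8a-tetramethyl-3,4,4a,5,6,7,8,8a-octahydronaphthalen-1-yl]pent-2-enal
Conditions: MnO2 (activated, 20 equiv), CH2Cl2, rt
Reagents that add atoms: none
Why: MnO2 oxidises the primary allylic alcohol to the enal under neutral heterogeneous conditions that should leave the alkene geometry and the silyl ether intact.

Step 17
Reactants: 27 (2E)-3-({[tert-butyl(dimethyl)silyl]oxy}methyl)-5-[(4aS,8aS)-2,5,5,8a-tetramethyl-3,4,4a,5,6,7,8,8a-octahydronaphthalen-1-yl]pent-2-enal; 28 4-methylfuran-2(5H)-one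
Product: 31 (5Z)-5-[(2E)-3-({[tert-butyl(dimethyl)silyl]oxy}methyl)-5-[(4aS,8aS)-2,5,5,8a-tetramethyl-3,4,4a,5,6,7,8,8a-octahydronaphthalen-1-yl]pent-2-en-1-ylidene]-4-methylfuran-2(5H)-one, via silyloxyfuran 29 (not isolated), via silyl aldol adduct 30 (not isolated)
Conditions: 28, TBSOTf (2.2 equiv), i-Pr2NEt (3 equiv), CH2Cl2, 0 °C; 27, −78 °C → rt; then DBU (2 equiv), rt
Reagents that add atoms: none
Why: Vinylogous Mukaiyama aldol addition of the in situ formed 2-silyloxyfuran 29 through its C5 position to the aldehyde, then base-induced elimination of silanol from adduct 30, should give the conjugated γ-alkylidene butenolide as the thermodynamically favoured Z isomer (C14 cis to the ring oxygen, away from the C17 methyl group).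

Step 18
Reactants: 31 (5Z)-5-[(2E)-3-({[tert-butyl(dimethyl)silyl]oxy}methyl)-5-[(4aS,8aS)-2,5,5,8a-tetramethyl-3,4,4a,5,6,7,8,8a-octahydronaphthalen-1-yl]pent-2-en-1-ylidene]-4-methylfuran-2(5H)-one
Product: 32 (5Z)-5-[(2E)-3-(hydroxymethyl)-5-[(4aS,8aS)-2,5,5,8a-tetramethyl-3,4,4a,5,6,7,8,8a-octahydronaphthalen-1-yl]pent-2-en-1-ylidene]-4-methylfuran-2(5H)-one (target)
Conditions: HF·pyridine, pyridine, THF, 0 °C → rt
Reagents that add atoms: none
Why: Buffered fluoride cleavage of the primary silyl ether should free the C13 hydroxymethyl group without opening the enol lactone.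

Compound list
1 | 3,3-dimethylglutaric anhydride | CC1(C)CC(=O)OC(=O)C1 | starting material
2 | 5-methoxy-3,3-dimethyl-5-oxopentanoic acid | COC(=O)CC(C)(C)CC(=O)O | intermediate
3 | propyne | CC#C | starting material
4 | methyl 5-chloro-3,3-dimethyl-5-oxopentanoate | COC(=O)CC(C)(C)CC(=O)Cl | intermediate
5 | methyl 3,3-dimethyl-5-oxooct-6-ynoate | COC(=O)CC(C)(C)CC(=O)C#CC | intermediate
6 | methyl (5R)-5-hydroxy-3,3-dimethyloct-6-ynoate | COC(=O)CC(C)(C)C[C@@H](O)C#CC | intermediate
7 | (5R,6Z)-7-iodo-3,3-dimethyloct-6-ene-1,5-diol | OCCC(C)(C)C[C@@H](O)/C=C(\I)C | intermediate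
8 | ethynyltrimethylsilane | C#C[Si](C)(C)C | starting material
9 | (5R,6Z)-3,3,7-trimethyl-9-(trimethylsilyl)non-6-en-8-yne-1,5-diol | OCCC(C)(C)C[C@@H](O)/C=C(C)\C#C[Si](C)(C)C | intermediate
10 | (6R)-4,4-dimethyl-6-[(1Z)-2-methyl-4-(trimethylsilyl)but-1-en-3-yn-1-yl]oxan-2-ol (both anomers) | OC1CC(C)(C)C[C@@H](O1)/C=C(C)\C#C[Si](C)(C)C | intermediate
11 | (6R)-4,4-dimethyl-6-[(1Z)-2-methyl-4-(trimethylsilyl)but-1-en-3-yn-1-yl]oxan-2-one | O=C1CC(C)(C)C[C@@H](O1)/C=C(C)\C#C[Si](C)(C)C | intermediate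
12 | {[(2R)-4,4-dimethyl-2-[(1Z)-2-methyl-4-(trimethylsilyl)but-1-en-3-yn-1-yl]-3,4-dihydro-2H-pyran-6-yl]oxy}trimethylsilane | C[Si](C)(C)OC1=CC(C)(C)C[C@@H](O1)/C=C(C)\C#C[Si](C)(C)C | intermediate
13 | trimethylsilyl (1S,2S)-2,6,6-trimethyl-2-[(trimethylsilyl)ethynyl]cyclohex-3-ene-1-carboxylate | C[Si](C)(C)OC(=O)[C@H]1C(C)(C)CC=C[C@]1(C)C#C[Si](C)(C)C | intermediate
14 | (1S,2S)-2,6,6-trimethyl-2-[(trimethylsilyl)ethynyl]cyclohex-3-ene-1-carboxylic acid | OC(=O)[C@H]1C(C)(C)CC=C[C@]1(C)C#C[Si](C)(C)C | intermediate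
15 | [(1S,2S)-2,6,6-trimethyl-2-[(trimethylsilyl)ethynyl]cyclohex-3-en-1-yl]methanol | OC[C@H]1C(C)(C)CC=C[C@]1(C)C#C[Si](C)(C)C | intermediate
16 | 2-methylallylmagnesium chloride | C=C(C)C[Mg]Cl | starting material
17 | [(1S,2S)-2,6,6-trimethyl-2-[(trimethylsilyl)ethynyl]cyclohex-3-en-1-yl]methyl trifluoromethanesulfonate | O=S(=O)(OC[C@H]1C(C)(C)CC=C[C@]1(C)C#C[Si](C)(C)C)C(F)(F)F | intermediate
18 | trimethyl{[(1S,6S)-1,5,5-trimethyl-6-(3-methylbut-3-en-1-yl)cyclohex-2-en-1-yl]ethynyl}silane | C=C(C)CC[C@H]1C(C)(C)CC=C[C@]1(C)C#C[Si](C)(C)C | intermediate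
19 | (3S,4S)-3-ethynyl-3,5,5-trimethyl-4-(3-methylbut-3-en-1-yl)cyclohex-1-ene | C=C(C)CC[C@H]1C(C)(C)CC=C[C@]1(C)C#C | intermediate
20 | (4aS,8aS)-1-ethenyl-2,5,5,8a-tetramethyl-3,4,4a,5,6,8a-hexahydronaphthalene | C=CC1=C(C)CC[C@H]2C(C)(C)CC=C[C@]12C | intermediate
21 | but-2-yne-1,4-diol | OCC#CCO | starting material
22 | 4-{[tert-butyl(dimethyl)silyl]oxy}but-2-yn-1-ol | OCC#CCO[Si](C)(C)C(C)(C)C | intermediate
23 | (2Z)-4-{[tert-butyl(dimethyl)silyl]oxy}-3-iodobut-2-en-1-ol | OC/C=C(\I)CO[Si](C)(C)C(C)(C)C | intermediate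
24 | 9-{2-[(4aS,8aS)-2,5,5,8a-tetramethyl-3,4,4a,5,6,8a-hexahydronaphthalen-1-yl]ethyl}-9-borabicyclo[3.3.1]nonane | C1CCC2CCCC1B2CCC1=C(C)CC[C@H]2C(C)(C)CC=C[C@]12C | intermediate
25 | (2E)-3-({[tert-butyl(dimethyl)silyl]oxy}methyl)-5-[(4aS,8aS)-2,5,5,8a-tetramethyl-3,4,4a,5,6,8a-hexahydronaphthalen-1-yl]pent-2-en-1-ol | OC/C=C(/CO[Si](C)(C)C(C)(C)C)CCC1=C(C)CC[C@H]2C(C)(C)CC=C[C@]12C | intermediate
26 | (2E)-3-({[tert-butyl(dimethyl)silyl]oxy}methyl)-5-[(4aS,8aS)-2,5,5,8a-tetramethyl-3,4,4a,5,6,7,8,8a-octahydronaphthalen-1-yl]pent-2-en-1-ol | OC/C=C(/CO[Si](C)(C)C(C)(C)C)CCC1=C(C)CC[C@H]2C(C)(C)CCC[C@]12C | intermediate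
27 | (2E)-3-({[tert-butyl(dimethyl)silyl]oxy}methyl)-5-[(4aS,8aS)-2,5,5,8a-tetramethyl-3,4,4a,5,6,7,8,8a-octahydronaphthalen-1-yl]pent-2-enal | O=C/C=C(/CO[Si](C)(C)C(C)(C)C)CCC1=C(C)CC[C@H]2C(C)(C)CCC[C@]12C | intermediate
28 | 4-methylfuran-2(5H)-one | CC1=CC(=O)OC1 | starting material
29 | tert-butyl(dimethyl)[(4-methylfuran-2-yl)oxy]silane | Cc1coc(O[Si](C)(C)C(C)(C)C)c1 | intermediate
30 | 5-[(2E)-1-{[tert-butyl(dimethyl)silyl]oxy}-3-({[tert-butyl(dimethyl)silyl]oxy}methyl)-5-[(4aS,8aS)-2,5,5,8a-tetramethyl-3,4,4a,5,6,7,8,8a-octahydronaphthalen-1-yl]pent-2-en-1-yl]-4-methylfuran-2(5H)-one (mixture at the two new centres) | CC1=CC(=O)OC1C(O[Si](C)(C)C(C)(C)C)/C=C(/CO[Si](C)(C)C(C)(C)C)CCC1=C(C)CC[C@H]2C(C)(C)CCC[C@]12C | intermediate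
31 | (5Z)-5-[(2E)-3-({[tert-butyl(dimethyl)silyl]oxy}methyl)-5-[(4aS,8aS)-2,5,5,8a-tetramethyl-3,4,4a,5,6,7,8,8a-octahydronaphthalen-1-yl]pent-2-en-1-ylidene]-4-methylfuran-2(5H)-one | CC1=CC(=O)O/C1=C\C=C(\CO[Si](C)(C)C(C)(C)C)CCC1=C(C)CC[C@H]2C(C)(C)CCC[C@]12C | intermediate
32 | (5Z)-5-[(2E)-3-(hydroxymethyl)-5-[(4aS,8aS)-2,5,5,8a-tetramethyl-3,4,4a,5,6,7,8,8a-octahydronaphthalen-1-yl]pent-2-en-1-ylidene]-4-methylfuran-2(5H)-one | CC1=CC(=O)O/C1=C\C=C(\CO)CCC1=C(C)CC[C@H]2C(C)(C)CCC[C@]12C | target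

Total step count: 18.
Longest linear sequence: 16 steps (steps 1–11 and 14–18); steps 12–13 make the side-chain fragment 23.

Steps most likely to fail

Step 7. The boat transition state must join a neopentyl-type enolate carbon to a fully substituted alkene terminus. It may be reached so slowly that the silyl ketene acetal is lost first, by hydrolysis or by fragmentation of the lactone enolate.

The fallback makes the same C5–C10 bond in an open-chain ester enolate Claisen rearrangement through a chair and closes ring A afterwards by olefin metathesis. It sets out from diol 9 and comes back at acid 14.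
- The primary hydroxyl is silylated (TBSCl, imidazole, CH2Cl2) to the mono-silyl ether F1.
- The secondary alcohol is esterified with 3,3-dimethylhex-5-enoic acid under Mitsunobu conditions (PPh3, diisopropyl azodicarboxylate) to the inverted (5S) ester F2. Inversion is needed because in the chair the carbinol substituent lies outside the allyl unit, not inside as in the tethered boat.
- Enolisation with LiN(i-Pr)2 in THF/DMPU and silylation with Me3SiCl give the (Z)-silyl ketene acetal F3.
- On warming, F3 should rearrange through the chair to the trimethylsilyl ester F4, which is hydrolysed to the open-chain acid F5 with C5 and C10 as in 14.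
- Ring-closing metathesis (second-generation Grubbs catalyst, CH2Cl2, 40 °C) joins the terminal alkene to C1, expels the former carbinol chain as an alkene and should return 14.

Step 11. The ruthenium carbene may add to the hindered alkyne in the wrong orientation, or fail to close on the 1,1-disubstituted alkene. The outcome would be endo closure to a seven-membered ring, or simple cross-metathesis of the alkyne with ethylene.

The fallback carries out the same reorganisation without a metal carbene reaching the hindered alkene. It sets out from 19 and comes back at 20.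
- PtCl2 (10 mol%, toluene, 80 °C) activates the alkyne as an electrophile.
- The gem-disubstituted alkene attacks through its CH2 terminus; the developing tertiary cationic character at C8 is now an advantage.
- The cyclopropyl platinum carbenoid opens by single cleavage to the same 1-vinylcyclohexene.
- No compound beyond those listed is made (entry F0).

Step 9. Substitution at the β,β-dibranched C6 may be so slow that elimination toward C5, or attack of the Grignard reagent at sulfur, consumes the triflate.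

The fallback builds C6–C7 by carbonyl olefination instead. It sets out from alcohol 15 and comes back at 18.
- Dess–Martin oxidation gives the aldehyde F6.
- Horner–Wadsworth–Emmons reaction with dimethyl (2-oxopropyl)phosphonate (NaH, THF) gives the (E)-enone F7.
- Conjugate reduction with [(Ph3P)CuH]6 gives the saturated methyl ketone F8.
- Wittig methylenation (Ph3P=CH2, THF) gives 18.

Further compounds
F1 | step 7 | (5R,6Z)-1-{[tert-butyl(dimethyl)silyl]oxy}-3,3,7-trimethyl-9-(trimethylsilyl)non-6-en-8-yn-5-ol | CC(C)(C)[Si](C)(C)OCCC(C)(C)C[C@@H](O)/C=C(C)\C#C[Si](C)(C)C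
F2 | step 7 | (5S,6Z)-1-{[tert-butyl(dimethyl)silyl]oxy}-3,3,7-trimethyl-9-(trimethylsilyl)non-6-en-8-yn-5-yl 3,3-dimethylhex-5-enoate | C=CCC(C)(C)CC(=O)O[C@@H](CC(C)(C)CCO[Si](C)(C)C(C)(C)C)/C=C(C)\C#C[Si](C)(C)C
F3 | step 7 | tert-butyl{[(5S,6Z)-5-({(1Z)-3,3-dimethyl-1-[(trimethylsilyl)oxy]hexa-1,5-dien-1-yl}oxy)-3,3,7-trimethyl-9-(trimethylsilyl)non-6-en-8-yn-1-yl]oxy}dimethylsilane | C=CCC(C)(C)/C=C(\O[Si](C)(C)C)O[C@@H](CC(C)(C)CCO[Si](C)(C)C(C)(C)C)/C=C(C)\C#C[Si](C)(C)C
F4 | step 7 | trimethylsilyl (2S,3S,4E)-9-{[tert-butyl(dimethyl)silyl]oxy}-3,7,7-trimethyl-2-(2-methylpent-4-en-2-yl)-3-[(trimethylsilyl)ethynyl]non-4-enoate | C[Si](C)(C)OC(=O)[C@@H](C(C)(C)CC=C)[C@@](C)(C#C[Si](C)(C)C)/C=C/CC(C)(C)CCO[Si](C)(C)C(C)(C)C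
F5 | step 7 | (2S,3S,4E)-9-{[tert-butyl(dimethyl)silyl]oxy}-3,7,7-trimethyl-2-(2-methylpent-4-en-2-yl)-3-[(trimethylsilyl)ethynyl]non-4-enoic acid | OC(=O)[C@@H](C(C)(C)CC=C)[C@@](C)(C#C[Si](C)(C)C)/C=C/CC(C)(C)CCO[Si](C)(C)C(C)(C)C
F0 | step 11 | none | none
F6 | step 9 | (1S,2S)-2,6,6-trimethyl-2-[(trimethylsilyl)ethynyl]cyclohex-3-ene-1-carbaldehyde | O=C[C@H]1C(C)(C)CC=C[C@]1(C)C#C[Si](C)(C)C
F7 | step 9 | (3E)-4-[(1S,2S)-2,6,6-trimethyl-2-[(trimethylsilyl)ethynyl]cyclohex-3-en-1-yl]but-3-en-2-one | CC(=O)/C=C/[C@H]1C(C)(C)CC=C[C@]1(C)C#C[Si](C)(C)C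
F8 | step 9 | 4-[(1S,2S)-2,6,6-trimethyl-2-[(trimethylsilyl)ethynyl]cyclohex-3-en-1-yl]butan-2-one | CC(=O)CC[C@H]1C(C)(C)CC=C[C@]1(C)C#C[Si](C)(C)C
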